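L that has become L.Z cannot work again, because that step runs one way, and Z cannot take more L than its own charge.

G 2.5 M; E 200 mM (held); L 40 mM; Z 14 mM; time 3.0 min

    D + L ⇌ D.L, settled at all times (K1 = 81 /M)
    G + D + L → L + Q (k2 = 0.76 /M²/s)
    E ⇌ D, rate k3*(csat - [D]) (k3 = 0.88 /s, csat = 200 mM)
    L + Z → L.Z (k4 = 300 /M/s)

1. how much Q there is at 3.0 min, in percent of the G charged
2. the change that raises the amount of Q at 3.0 min, in percent of the G charged most ("none" if none brings more than 2 percentage points) (eta / theta / zeta / none)
3. amount of Q at 3.0 min, in percent of the G charged, after zeta

- at the start none of D is dissolved
- run time (flask): 3.0 min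

- eta: doubling the transfer coefficient of step 3, all else as stated
- theta: doubling the amount of L, all else as stated
- zeta: doubling the saturation concentration of E, all else as stated

I turned the question round and asked what the charges would have to be for Z to silence the flask: Z would have to match L, one for one. It stood at 35.0% of the L charge, so 65.0% of the L survived; I called this the working share, the part of the charged L that Z leaves over. Even with dissolved D holding L down, I reckoned the half-life of Z at 1.53 s, much shorter than 3.0 min, so I let the share stand from the start.

Next I sought the concentration that sets the order of the rate. Free L was 5.81% of the working share, and because K1 times saturation, 16.2, far exceeds one, D dropped out of the order. The rate was pseudo-first-order in G, with constant 2.30 × 10⁻⁴ /s. Its demand of 0.574 mM/s was far less than the 176 mM/s that step 3 delivers into a solution empty of D, so I held D at saturation and eta promised nothing.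

That gave me 4.05% of G as Q. Doubling L raised the working share to 82.5% of a doubled charge and gave 9.97%, while zeta gave 4.17%, so I chose theta.

The forecast gave 4.04%, 4.16% after zeta and theta as best, holding that “Z is a fast poison”.

The simulation gave 4.05%, 4.18% after zeta, and theta as best, with 5.9 percentage points gained against 0.0071 points for eta. In the flask at 0.0248 min, the half-life of Z was 1.0 s, far shorter than the 50 min of G, and by 0.300 min L.Z stood at 35.0% of the catalyst, the complement of the working share. In the neighbour flask with 0.056 M of Z, the rule left no working share and a surplus of 28.6% of the Z charge; there L.Z stood at 100%, Z at 29% of its charge, and Q at 0.0163%.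

(The numbers are assumed; the result is computed.)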